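Over 2.0 h at fixed temperature, this flask feeds solid substrate and held gas into a solution where they join to target, and dissolved substrate also consumes target.

solid substrate 0.22 M; gas 39 mM (held); time 2.0 h

    solid substrate ⇌ dissolved substrate, rate k1*(cs1 - [dissolved substrate]) while solid is left; crystals form when [dissolved substrate] > cs1 (cs1 = 0.10 M, k1 = 0.063 /min)
    dissolved substrate + partner ⇌ target (K2 = 11 /M, k2 = 2.0 /M/min)
    dissolved substrate + target → side product (k3 = 0.51 /M/min)
    solid product ⇌ target, rate k4*(cs4 - [target]) while solid is left; crystals form when [target] > cs4 (cs4 = 0.056 M, k4 = 2.5 /min)
    gas ⇌ partner, rate k5*(csat - [partner]) (k5 = 0.17 /min, csat = 39 mM)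
    target ⇌ isomer of the product (K6 = 0.10, k6 = 0.022 /min)

- percentages count the solid substrate that a species holds: one side product counts as two
- target is meant together with its solid product
- solid, in amounts per volume of the solution: solid substrate, solid product
- at the start none of partner is dissolved
- at the start none of the solid substrate is in solution
- dissolved substrate means what is dissolved; the solid is not counted in it
- run time (flask): 2.0 h

1. amount of target and solid product together at 2.0 h, in percent of the solid substrate charged
2. concentration of dissolved substrate in solution at 2.0 h, in percent of saturation

Target crystallises above its solubility, and the joining equilibrium puts a ceiling on dissolved target, reached with dissolved substrate and partner both at saturation. I fold this into one number: N = 11 /M × 0.10 M × 39 mM / 0.056 M = 0.766, the fill ratio, which is dissolved target at its ceiling divided by its solubility, the supersaturation ratio at that ceiling. It stands below one, so I expect no solid product, and y has a ceiling of 19.5% of the charge.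

One number is not enough: N holds no clock. At the ceiling the side step runs at 0.00219 M/min and each event takes two substrate units, so at that rate it takes up the charge in 50.3 min, less than the run. I therefore commit to y below the ceiling and sat below saturation, and to nothing tighter.

The forecast is tighter: y = 8.7% (7.5% to 10%) and sat = 50% (38% to 62%), with the remark “so solid product never forms”. My reckoning does not give those figures.

The simulation gives y = 8.29% and sat = 47.8%, inside the forecast's ranges.

N carries on if standing concentrations replace the saturation values. In this flask at 2.0 h, with partner at 0.0372 M, N becomes 0.349, less than 0.766, which gives a share of 8.88% against the 8.29% found. The neighbouring flask is the same flask read at 8.0 h, and its y is less than this flask's. In that flask dissolved substrate holds 3.57% of the charge and partner stands at 0.0390 M, so N = 0.0601 and the share is 1.53%; its y reads 1.52%.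

The rate constants were chosen freely; what happens was integrated by code.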